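**Plan**

1. Numbering (germacrane): lactone C12(=O)–O–C8, exocyclic methylene C11=C13, ring-fusion carbon C7, acyloxy carbinol C6, C4=C5 with C15H2O on C4, carbinol C3, C1=C10 with methyl C14 on C10, methylenes C9 and C2.
2. Enabling feature: in the α-methylene-γ-butyrolactone ring (O–C8–C7–C11(=C13)–C12) the β-carbon C7 carries the oxygenated C6 of the ten-membered ring, so C6(O)–C7–C11=C13 is a homoallylic alcohol. Cutting C6–C7 (after removal of the C6 acyl group and masking of O3 as a silyl ether) leads to the open-chain C6 enal 26, which carries a 3-(bromomethyl)butenolide.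
3. Further cuts: butenolide C7=C11 (ring-closing metathesis) and O8–C12 (ester); C4–C15 (Stille); C3–C4 (acetylide + Weinreb amide); C1–C2 (alkenyl iodide + zinc enolate); C10–C14 (carboalumination); C9–C10 (acetylide + epoxide) and the vinyl carbon on C7 (sulfonium ylide).
4. Forward: the chain is grown linearly from C8 to C6; the butenolide ring is closed first, then the ten-membered carbocycle by a CrCl2-mediated allylation that also creates the exocyclic methylene; esterification at O6 and desilylation at O3 finish the synthesis.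
5. Stereochemistry: C8 from (S)-epichlorohydrin; C3 from asymmetric transfer hydrogenation of an ynone; both acyl centres from (R)-2-methylbutanoic acid; 1(10)E from syn-carboalumination and 4E from hydroxyl-directed trans-hydrostannation; C6 and C7 arise in the ring closure under control of C8 and a chair transition state.

Key step: step 17

Assumption: both acyl residues are (R)-2-methylbutanoyl, as the structure requires, and compounds 1, 2, 10, 13, 19, 21 and 24 are taken as purchasable.

**Route**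

Step 1
Reactants: 1 (S)-epichlorohydrin; 2 ethynyltrimethylsilane
Product: 3 (S)-1-chloro-5-(trimethylsilyl)pent-4-yn-2-ol
Conditions: 2, n-BuLi, THF, −78 °C; BF3·OEt2; then 1, −78 °C; aq. NH4Cl
Reagents that add atoms: none
Why: Yamaguchi–Hirao alkynylation: the BF3-activated epoxide is opened by the lithium acetylide in an SN2 reaction at the unsubstituted carbon, so the chloride is kept and the C8 stereocentre of 1 is carried over unchanged.

Step 2
Reactants: 3 (S)-1-chloro-5-(trimethylsilyl)pent-4-yn-2-ol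
Product: 5 (S)-6-(trimethylsilyl)hex-1-en-5-yn-3-ol, via epoxide 4 (not isolated)
Conditions: Me3S+ I− (4 equiv), n-BuLi (3.8 equiv), THF, −10 °C → rt
Reagents that add atoms: trimethylsulfonium iodide, C[S+](C)C.[I-]
Why: The ylide first acts as base to close the epoxide 4, then opens it at the terminal carbon, and a second ylide equivalent induces loss of dimethyl sulfide from the sulfonium alkoxide (one-carbon homologation of an epoxide to an allylic alcohol with the Corey–Chaykovsky reagent), which leaves C8 untouched.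

Step 3
Reactants: 5 (S)-6-(trimethylsilyl)hex-1-en-5-yn-3-ol
Product: 7 (S)-triethyl(hex-1-en-5-yn-3-yloxy)silane, via bis-silyl ether 6 (not isolated)
Conditions: Et3SiCl, imidazole, CH2Cl2, 0 °C → rt; then K2CO3, MeOH, rt
Reagents that add atoms: chlorotriethylsilane, CC[Si](Cl)(CC)CC
Why: Silyl ether formation followed by methanolysis of the alkynyl C–Si bond (protodesilylation), to which the secondary triethylsilyl ether should be stable at room temperature.

Step 4
Reactants: 7 (S)-triethyl(hex-1-en-5-yn-3-yloxy)silane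
Product: 9 (3S,5E)-6-iodo-5-methyl-3-(triethylsilyloxy)hexa-1,5-diene, via alkenylalane 8 (not isolated)
Conditions: Me3Al (2.5 equiv), Cp2ZrCl2 (0.25 equiv), CH2Cl2, 0 °C → rt; then I2, THF, −30 °C
Reagents that add atoms: trimethylaluminium, C[Al](C)C; iodine, II
Why: Negishi carboalumination catalysed by Cp2ZrCl2 adds methyl and aluminium syn across the terminal alkyne with methyl on the internal carbon, and iodinolysis of the alkenylalane 8 with retention fixes the 1(10)E geometry; the monosubstituted alkene reacts far more slowly.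

Step 5
Reactants: 9 (3S,5E)-6-iodo-5-methyl-3-(triethylsilyloxy)hexa-1,5-diene; 10 ethyl bromoacetate
Product: 11 ethyl (3E,6S)-4-methyl-6-(triethylsilyloxy)octa-3,7-dienoate
Conditions: 10, Zn dust (Me3SiCl-activated), THF, 40 °C; then 9, Pd(PPh3)4 (5 mol %), THF/DMPU, 50 °C
Reagents that add atoms: none
Why: Negishi-type cross-coupling of the Reformatsky reagent with the alkenyl iodide under Pd(PPh3)4 catalysis forms the C1–C2 bond with retention of the alkene geometry and gives the β,γ-unsaturated ester.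

Step 6
Reactants: 11 ethyl (3E,6S)-4-methyl-6-(triethylsilyloxy)octa-3,7-dienoate
Product: 12 (3E,6S)-N-methoxy-N,4-dimethyl-6-(triethylsilyloxy)octa-3,7-dienamide
Conditions: MeNH(OMe)·HCl, iPrMgCl, THF, −20 → 0 °C
Reagents that add atoms: N,O-dimethylhydroxylamine hydrochloride, CNOC.Cl
Why: Aminolysis of the ester by the chloromagnesium amide of N,O-dimethylhydroxylamine (Weinreb amide formation) proceeds below 0 °C, where the skipped alkene should not move into conjugation.

Step 7
Reactants: 12 (3E,6S)-N-methoxy-N,4-dimethyl-6-(triethylsilyloxy)octa-3,7-dienamide; 13 3,3-diethoxyprop-1-yne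
Product: 14 (6E,9S)-1,1-diethoxy-7-methyl-9-(triethylsilyloxy)undeca-6,10-dien-2-yn-4-one
Conditions: 13, n-BuLi, THF, −78 °C; then 12, −78 → −20 °C; aq. NH4Cl
Reagents that add atoms: none
Why: Weinreb ketone synthesis: the lithium acetylide adds once, because the chelated tetrahedral adduct collapses to the ynone only on aqueous work-up, and the weakly basic acetylide does not enolise the amide.

Step 8
Reactants: 14 (6E,9S)-1,1-diethoxy-7-methyl-9-(triethylsilyloxy)undeca-6,10-dien-2-yn-4-one
Product: 15 (4R,6E,9S)-1,1-diethoxy-7-methyl-9-(triethylsilyloxy)undeca-6,10-dien-2-yn-4-ol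
Conditions: Ru[(R,R)-TsDPEN](p-cymene) (2 mol %), iPrOH, rt
Reagents that add atoms: none
Why: Noyori asymmetric transfer hydrogenation of an alkynyl ketone, in which the alkyne takes the place of the aryl group of an aryl ketone, so the (R,R)-catalyst should deliver hydride to give the 3R carbinol under base-free conditions that spare the acidic C2 methylene.

Step 9
Reactants: 15 (4R,6E,9S)-1,1-diethoxy-7-methyl-9-(triethylsilyloxy)undeca-6,10-dien-2-yn-4-ol
Product: 16 (2Z,4R,6E,9S)-1,1-diethoxy-7-methyl-3-(tributylstannyl)-9-(triethylsilyloxy)undeca-2,6,10-trien-4-ol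
Conditions: Bu3SnH (1.1 equiv), [Cp*RuCl]4 (1.5 mol %), CH2Cl2, rt
Reagents that add atoms: tributyltin hydride, CCCC[SnH](CCCC)CCCC
Why: Hydroxyl-directed trans-hydrostannation of a propargylic alcohol with [Cp*RuCl]4: hydrogen bonding of the OH group to the chloride ligand places tin on the alkyne carbon next to the carbinol (C4) and hydrogen trans to it on C5, which puts tin cis to C6, where C15 must later stand.

Step 10
Reactants: 16 (2Z,4R,6E,9S)-1,1-diethoxy-7-methyl-3-(tributylstannyl)-9-(triethylsilyloxy)undeca-2,6,10-trien-4-ol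
Product: 17 (2Z,4R,6E,9S)-1,1-diethoxy-3-iodo-7-methyl-9-(triethylsilyloxy)undeca-2,6,10-trien-4-ol
Conditions: I2 (1.0 equiv), CH2Cl2, −78 °C
Reagents that add atoms: iodine, II
Why: Iododestannylation is an ipso substitution with retention of alkene geometry and should be much faster at −78 °C than iodoetherification or addition to the other alkenes.

Step 11
Reactants: 17 (2Z,4R,6E,9S)-1,1-diethoxy-3-iodo-7-methyl-9-(triethylsilyloxy)undeca-2,6,10-trien-4-ol
Product: 18 (2Z,4R,6E,9S)-4-(tert-butyldimethylsilyloxy)-1,1-diethoxy-3-iodo-7-methyl-9-(triethylsilyloxy)undeca-2,6,10-triene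
Conditions: tBuMe2SiCl, imidazole, DMF, rt
Reagents that add atoms: tert-butyldimethylsilyl chloride, CC(C)(C)[Si](C)(C)Cl
Why: Silylation of the hindered secondary allylic alcohol with the silyl chloride and imidazole avoids silyl triflates, which would attack the diethyl acetal.

Step 12
Reactants: 18 (2Z,4R,6E,9S)-4-(tert-butyldimethylsilyloxy)-1,1-diethoxy-3-iodo-7-methyl-9-(triethylsilyloxy)undeca-2,6,10-triene; 19 (tributylstannyl)methanol
Product: 20 (2E)-2-[(1R,3E,6S)-1-(tert-butyldimethylsilyloxy)-4-methyl-6-(triethylsilyloxy)octa-3,7-dien-1-yl]-4,4-diethoxybut-2-en-1-ol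
Conditions: 19 (1.5 equiv), Pd(PPh3)4 (10 mol %), toluene, 90 °C
Reagents that add atoms: none
Why: Kosugi–Migita–Stille coupling of the alkenyl iodide with the hydroxymethylstannane transfers the CH2OH group with retention under neutral conditions, which sets the 4E geometry (C15 cis to C6).

Step 13
Reactants: 20 (2E)-2-[(1R,3E,6S)-1-(tert-butyldimethylsilyloxy)-4-methyl-6-(triethylsilyloxy)octa-3,7-dien-1-yl]-4,4-diethoxybut-2-en-1-ol; 21 (R)-2-methylbutanoic acid
Product: 22 (2E)-2-[(1R,3E,6S)-1-(tert-butyldimethylsilyloxy)-4-methyl-6-(triethylsilyloxy)octa-3,7-dien-1-yl]-4,4-diethoxybut-2-en-1-yl (2R)-2-methylbutanoate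
Conditions: 21, DCC, DMAP (cat.), CH2Cl2, 0 °C → rt
Reagents that add atoms: none
Why: Steglich esterification of the primary allylic alcohol installs the first (R)-2-methylbutanoate under mild conditions with little risk to the α-stereocentre of the acid.

Step 14
Reactants: 22 (2E)-2-[(1R,3E,6S)-1-(tert-butyldimethylsilyloxy)-4-methyl-6-(triethylsilyloxy)octa-3,7-dien-1-yl]-4,4-diethoxybut-2-en-1-yl (2R)-2-methylbutanoate
Product: 23 (2E)-2-[(1R,3E,6S)-1-(tert-butyldimethylsilyloxy)-6-hydroxy-4-methylocta-3,7-dien-1-yl]-4-oxobut-2-en-1-yl (2R)-2-methylbutanoate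
Conditions: AcOH/THF/H2O (3:1:1), rt
Reagents that add atoms: water, O
Why: Selective acid hydrolysis: aqueous acetic acid cleaves the secondary triethylsilyl ether and the conjugated acetal while the more hindered tert-butyldimethylsilyl ether survives, and the enal keeps the geometry with the formyl group cis to the smaller CH2O substituent, which is also the more stable one.

Step 15
Reactants: 23 (2E)-2-[(1R,3E,6S)-1-(tert-butyldimethylsilyloxy)-6-hydroxy-4-methylocta-3,7-dien-1-yl]-4-oxobut-2-en-1-yl (2R)-2-methylbutanoate; 24 2-(bromomethyl)acrylic acid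
Product: 25 (3S,5E,8R,9E)-8-(tert-butyldimethylsilyloxy)-5-methyl-9-({[(2R)-2-methylbutanoyl]oxy}methyl)-11-oxoundeca-1,5,9-trien-3-yl 2-(bromomethyl)prop-2-enoate
Conditions: 24, DCC, DMAP (5 mol %), CH2Cl2, −10 °C → rt
Reagents that add atoms: none
Why: Steglich esterification of the only free hydroxyl group; low temperature and a small amount of DMAP limit SN2' attack on the allylic bromide.

Step 16
Reactants: 25 (3S,5E,8R,9E)-8-(tert-butyldimethylsilyloxy)-5-methyl-9-({[(2R)-2-methylbutanoyl]oxy}methyl)-11-oxoundeca-1,5,9-trien-3-yl 2-(bromomethyl)prop-2-enoate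
Product: 26 (2E)-2-{(1R,3E)-5-[(2S)-4-(bromomethyl)-5-oxo-2,5-dihydrofuran-2-yl]-1-(tert-butyldimethylsilyloxy)-4-methylpent-3-en-1-yl}-4-oxobut-2-en-1-yl (2R)-2-methylbutanoate
Conditions: second-generation Hoveyda–Grubbs catalyst (H2IMes)Cl2Ru=CH(C6H4-2-OiPr) (10 mol %), toluene (5 mM), 80 °C
Reagents that add atoms: none
Why: Ring-closing metathesis between the vinyl group and the 1,1-disubstituted acrylate closes the five-membered butenolide with loss of ethene; the phosphine-free catalyst should tolerate the allylic bromide, and the trisubstituted alkenes are too hindered to take part.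

Step 17
Reactants: 26 (2E)-2-{(1R,3E)-5-[(2S)-4-(bromomethyl)-5-oxo-2,5-dihydrofuran-2-yl]-1-(tert-butyldimethylsilyloxy)-4-methylpent-3-en-1-yl}-4-oxobut-2-en-1-yl (2R)-2-methylbutanoate
Product: 28 (3R,6R,7S,8S)-3-(tert-butyldimethylsilyloxy)-6-hydroxy-15-[(2R)-2-methylbutanoyloxy]germacra-1(10)E,4E,11(13)-trien-12,8-olide, via allylchromium 27 (not isolated)
Conditions: CrCl2 (12 equiv), THF, rt, syringe-pump addition of 26 over 10 h (final 2 mM); aq. NH4Cl
Reagents that add atoms: none
Why: Two equivalents of CrCl2 reduce the allylic C13–Br bond of 26 to the trivalent allylchromium 27, which adds through its γ-carbon C7 (allyl transposition) to the C6 aldehyde in a closed six-membered Zimmerman–Traxler transition state, creating the C6–C7 bond and the exocyclic C11=C13 methylene in the same event. The closest known reaction type is the Nozaki–Hiyama–Kishi (chromium Barbier) allylation of aldehydes with 3-(bromomethyl)butenolides, together with its intramolecular use for medium and large carbocycles. The ten-membered carbocycle closes by attack on the carbonyl carbon with the C=O bond outside the new ring (10-exo-trig). C7 is set by the resident C8 stereocentre, because C6 adds to the butenolide face opposite to the C9 branch, which gives the trans-fused lactone; C6 is set by the chair, in which the C7–C8 bond is locked trans to CH2Cr by the lactone ring and the alkenyl residue C5 of the aldehyde lies equatorial, which gives the anti arrangement of the C6 oxygen and the C7–C8 bond, that is 6R. The step needs γ- over α-attack of the allyl unit, 1,2- over 1,4-addition to the enal, ring closure over intermolecular reaction and tolerance of the ester and lactone; these are secured by the SE2' preference and carbonyl selectivity of allylchromium reagents, by their low basicity, and by slow addition at 2 mM. The E,E-configured 1(10),4-diene tether already has the shape of the germacrane ring, holds C6 near C7, and is expected to favour the same chair.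

Step 18
Reactants: 28 (3R,6R,7S,8S)-3-(tert-butyldimethylsilyloxy)-6-hydroxy-15-[(2R)-2-methylbutanoyloxy]germacra-1(10)E,4E,11(13)-trien-12,8-olide; 21 (R)-2-methylbutanoic acid
Product: 29 (3R,6R,7R,8S)-3-(tert-butyldimethylsilyloxy)-6,15-bis[(2R)-2-methylbutanoyloxy]germacra-1(10)E,4E,11(13)-trien-12,8-olide
Conditions: 21 (3 equiv), DCC, DMAP, CH2Cl2, 0 °C → rt
Reagents that add atoms: none
Why: Steglich esterification of the secondary allylic C6 alcohol; an acyl shift from O15 to O6 beforehand would be of no consequence, because both oxygens end up with the same acyl group.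

Step 19
Reactants: 29 (3R,6R,7R,8S)-3-(tert-butyldimethylsilyloxy)-6,15-bis[(2R)-2-methylbutanoyloxy]germacra-1(10)E,4E,11(13)-trien-12,8-olide
Product: 30 (3R,6R,7R,8S)-3-hydroxy-6,15-bis[(2R)-2-methylbutanoyloxy]germacra-1(10)E,4E,11(13)-trien-12,8-olide
Conditions: HF·pyridine, pyridine, THF, 0 °C → rt
Reagents that add atoms: none
Why: Buffered fluoride cleavage of the silyl ether (desilylation) should free the C3 hydroxyl without touching the esters or the α-methylene lactone.

**Compound list**

1 | (S)-epichlorohydrin, (S)-2-(chloromethyl)oxirane | ClC[C@@H]1CO1 | starting material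
2 | ethynyltrimethylsilane | C#C[Si](C)(C)C | starting material
3 | (S)-1-chloro-5-(trimethylsilyl)pent-4-yn-2-ol | ClC[C@@H](O)CC#C[Si](C)(C)C | intermediate
4 | (S)-trimethyl[3-(oxiran-2-yl)prop-1-yn-1-yl]silane | C[Si](C)(C)C#CC[C@H]1CO1 | intermediate
5 | (S)-6-(trimethylsilyl)hex-1-en-5-yn-3-ol | C=C[C@@H](O)CC#C[Si](C)(C)C | intermediate
6 | (S)-triethyl{[6-(trimethylsilyl)hex-1-en-5-yn-3-yl]oxy}silane | C=C[C@@H](O[Si](CC)(CC)CC)CC#C[Si](C)(C)C | intermediate
7 | (S)-triethyl(hex-1-en-5-yn-3-yloxy)silane | C=C[C@@H](O[Si](CC)(CC)CC)CC#C | intermediate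
8 | dimethyl[(1E,4S)-2-methyl-4-(triethylsilyloxy)hexa-1,5-dien-1-yl]alane | C=C[C@@H](O[Si](CC)(CC)CC)C/C(C)=C/[Al](C)C | intermediate
9 | (3S,5E)-6-iodo-5-methyl-3-(triethylsilyloxy)hexa-1,5-diene | C=C[C@@H](O[Si](CC)(CC)CC)C/C(C)=C/I | intermediate
10 | ethyl bromoacetate | CCOC(=O)CBr | starting material
11 | ethyl (3E,6S)-4-methyl-6-(triethylsilyloxy)octa-3,7-dienoate | C=C[C@@H](O[Si](CC)(CC)CC)C/C(C)=C/CC(=O)OCC | intermediate
12 | (3E,6S)-N-methoxy-N,4-dimethyl-6-(triethylsilyloxy)octa-3,7-dienamide | C=C[C@@H](O[Si](CC)(CC)CC)C/C(C)=C/CC(=O)N(C)OC | intermediate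
13 | 3,3-diethoxyprop-1-yne | C#CC(OCC)OCC | starting material
14 | (6E,9S)-1,1-diethoxy-7-methyl-9-(triethylsilyloxy)undeca-6,10-dien-2-yn-4-one | C=C[C@@H](O[Si](CC)(CC)CC)C/C(C)=C/CC(=O)C#CC(OCC)OCC | intermediate
15 | (4R,6E,9S)-1,1-diethoxy-7-methyl-9-(triethylsilyloxy)undeca-6,10-dien-2-yn-4-ol | C=C[C@@H](O[Si](CC)(CC)CC)C/C(C)=C/C[C@@H](O)C#CC(OCC)OCC | intermediate
16 | (2Z,4R,6E,9S)-1,1-diethoxy-7-methyl-3-(tributylstannyl)-9-(triethylsilyloxy)undeca-2,6,10-trien-4-ol | C=C[C@@H](O[Si](CC)(CC)CC)C/C(C)=C/C[C@@H](O)/C([Sn](CCCC)(CCCC)CCCC)=C/C(OCC)OCC | intermediate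
17 | (2Z,4R,6E,9S)-1,1-diethoxy-3-iodo-7-methyl-9-(triethylsilyloxy)undeca-2,6,10-trien-4-ol | C=C[C@@H](O[Si](CC)(CC)CC)C/C(C)=C/C[C@@H](O)/C(I)=C/C(OCC)OCC | intermediate
18 | (2Z,4R,6E,9S)-4-(tert-butyldimethylsilyloxy)-1,1-diethoxy-3-iodo-7-methyl-9-(triethylsilyloxy)undeca-2,6,10-triene | C=C[C@@H](O[Si](CC)(CC)CC)C/C(C)=C/C[C@@H](O[Si](C)(C)C(C)(C)C)/C(I)=C/C(OCC)OCC | intermediate
19 | (tributylstannyl)methanol | OC[Sn](CCCC)(CCCC)CCCC | starting material
20 | (2E)-2-[(1R,3E,6S)-1-(tert-butyldimethylsilyloxy)-4-methyl-6-(triethylsilyloxy)octa-3,7-dien-1-yl]-4,4-diethoxybut-2-en-1-ol | C=C[C@@H](O[Si](CC)(CC)CC)C/C(C)=C/C[C@@H](O[Si](C)(C)C(C)(C)C)/C(CO)=C/C(OCC)OCC | intermediate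
21 | (R)-2-methylbutanoic acid | CC[C@@H](C)C(=O)O | starting material
22 | (2E)-2-[(1R,3E,6S)-1-(tert-butyldimethylsilyloxy)-4-methyl-6-(triethylsilyloxy)octa-3,7-dien-1-yl]-4,4-diethoxybut-2-en-1-yl (2R)-2-methylbutanoate | C=C[C@@H](O[Si](CC)(CC)CC)C/C(C)=C/C[C@@H](O[Si](C)(C)C(C)(C)C)/C(COC(=O)[C@H](C)CC)=C/C(OCC)OCC | intermediate
23 | (2E)-2-[(1R,3E,6S)-1-(tert-butyldimethylsilyloxy)-6-hydroxy-4-methylocta-3,7-dien-1-yl]-4-oxobut-2-en-1-yl (2R)-2-methylbutanoate | C=C[C@@H](O)C/C(C)=C/C[C@@H](O[Si](C)(C)C(C)(C)C)/C(COC(=O)[C@H](C)CC)=C/C=O | intermediate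
24 | 2-(bromomethyl)acrylic acid | C=C(CBr)C(=O)O | starting material
25 | (3S,5E,8R,9E)-8-(tert-butyldimethylsilyloxy)-5-methyl-9-({[(2R)-2-methylbutanoyl]oxy}methyl)-11-oxoundeca-1,5,9-trien-3-yl 2-(bromomethyl)prop-2-enoate | C=C(CBr)C(=O)O[C@H](C=C)C/C(C)=C/C[C@@H](O[Si](C)(C)C(C)(C)C)/C(COC(=O)[C@H](C)CC)=C/C=O | intermediate
26 | (2E)-2-{(1R,3E)-5-[(2S)-4-(bromomethyl)-5-oxo-2,5-dihydrofuran-2-yl]-1-(tert-butyldimethylsilyloxy)-4-methylpent-3-en-1-yl}-4-oxobut-2-en-1-yl (2R)-2-methylbutanoate | O=C1O[C@@H](C/C(C)=C/C[C@@H](O[Si](C)(C)C(C)(C)C)/C(COC(=O)[C@H](C)CC)=C/C=O)C=C1CBr | intermediate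
27 | dichlorochromium allyl species of 26 (CrCl2 in place of Br on C13) | O=C1O[C@@H](C/C(C)=C/C[C@@H](O[Si](C)(C)C(C)(C)C)/C(COC(=O)[C@H](C)CC)=C/C=O)C=C1C[Cr](Cl)Cl | intermediate
28 | (3R,6R,7S,8S)-3-(tert-butyldimethylsilyloxy)-6-hydroxy-15-[(2R)-2-methylbutanoyloxy]germacra-1(10)E,4E,11(13)-trien-12,8-olide | C=C1C(=O)O[C@H]2C/C(C)=C/C[C@@H](O[Si](C)(C)C(C)(C)C)/C(COC(=O)[C@H](C)CC)=C/[C@@H](O)[C@H]12 | intermediate
29 | (3R,6R,7R,8S)-3-(tert-butyldimethylsilyloxy)-6,15-bis[(2R)-2-methylbutanoyloxy]germacra-1(10)E,4E,11(13)-trien-12,8-olide | C=C1C(=O)O[C@H]2C/C(C)=C/C[C@@H](O[Si](C)(C)C(C)(C)C)/C(COC(=O)[C@H](C)CC)=C/[C@@H](OC(=O)[C@H](C)CC)[C@H]12 | intermediate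
30 | (3R,6R,7R,8S)-3-hydroxy-6,15-bis[(2R)-2-methylbutanoyloxy]germacra-1(10)E,4E,11(13)-trien-12,8-olide (CNP0164325.1) | C=C1C(=O)O[C@H]2C/C(C)=C/C[C@@H](O)/C(COC(=O)[C@H](C)CC)=C/[C@@H](OC(=O)[C@H](C)CC)[C@H]12 | target

**Count and risks**

Total step count: 19. Longest linear sequence: 19 steps (from 1 to 30).

Steps most likely to fail:

1. Step 17 (ring closure). The strain of the forming ten-membered ring may push the aldehyde through a boat, or through the chair with C5 axial, so that facial selectivity at C6 is lost; intermolecular allylation may also compete. Fallback: starting from 26, the chromium ring closure is run without relying on control at C6, and the C6-epimeric alcohol (3R,6S,7S,8S)-3-(tert-butyldimethylsilyloxy)-6-hydroxy-15-[(2R)-2-methylbutanoyloxy]germacra-1(10)E,4E,11(13)-trien-12,8-olide F1 is carried on. Mitsunobu esterification of F1 with 21 (PPh3, diisopropyl azodicarboxylate, toluene, 0 °C) should form the ester with SN2 inversion at C6 and come back to the route at 29. Any 28 formed alongside goes through step 18, so both epimers converge and C6 is then fixed by inversion, not by the transition state.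

2. Step 16 (metathesis with the allylic bromide in place). The catalyst may be deactivated by the allylic bromide, and closure onto the electron-poor 1,1-disubstituted acrylate may be slow; SN2' loss of bromide during step 15 belongs to the same risk. Fallback: starting from 23, Steglich esterification with 2-{[(4-methoxybenzyl)oxy]methyl}acrylic acid gives (3S,5E,8R,9E)-8-(tert-butyldimethylsilyloxy)-5-methyl-9-({[(2R)-2-methylbutanoyl]oxy}methyl)-11-oxoundeca-1,5,9-trien-3-yl 2-{[(4-methoxybenzyl)oxy]methyl}prop-2-enoate F2. Ring-closing metathesis with the same catalyst gives the 4-{[(4-methoxybenzyl)oxy]methyl} analogue of 26, F3. DDQ in CH2Cl2/pH 7 buffer removes the benzyl ether to give the 4-(hydroxymethyl) analogue of 26, F4. Appel bromination (CBr4, PPh3, CH2Cl2, 0 °C) then comes back to the route at 26, so the bromide is introduced only after the ring is closed.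

3. Step 12 (hydroxymethylation). Transmetalation at the hindered iodide next to the silyloxy carbinol may be slow, and protodeiodination may take over. Fallback: starting from 18, methoxycarbonylation (Pd(OAc)2, PPh3, CO 1 atm, Et3N, MeOH/DMF, 60 °C) should give, with retention, methyl (2Z)-2-[(1R,3E,6S)-1-(tert-butyldimethylsilyloxy)-4-methyl-6-(triethylsilyloxy)octa-3,7-dien-1-yl]-4,4-diethoxybut-2-enoate F5. Reduction with diisobutylaluminium hydride (iBu2AlH, CH2Cl2, −78 °C) then comes back to the route at 20.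

**Further compounds**

F1 | step 17 | (3R,6S,7S,8S)-3-(tert-butyldimethylsilyloxy)-6-hydroxy-15-[(2R)-2-methylbutanoyloxy]germacra-1(10)E,4E,11(13)-trien-12,8-olide | C=C1C(=O)O[C@H]2C/C(C)=C/C[C@@H](O[Si](C)(C)C(C)(C)C)/C(COC(=O)[C@H](C)CC)=C/[C@H](O)[C@H]12
F2 | step 16 | (3S,5E,8R,9E)-8-(tert-butyldimethylsilyloxy)-5-methyl-9-({[(2R)-2-methylbutanoyl]oxy}methyl)-11-oxoundeca-1,5,9-trien-3-yl 2-{[(4-methoxybenzyl)oxy]methyl}prop-2-enoate | C=C(COCc1ccc(OC)cc1)C(=O)O[C@H](C=C)C/C(C)=C/C[C@@H](O[Si](C)(C)C(C)(C)C)/C(COC(=O)[C@H](C)CC)=C/C=O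
F3 | step 16 | (2E)-2-{(1R,3E)-1-(tert-butyldimethylsilyloxy)-5-[(2S)-4-{[(4-methoxybenzyl)oxy]methyl}-5-oxo-2,5-dihydrofuran-2-yl]-4-methylpent-3-en-1-yl}-4-oxobut-2-en-1-yl (2R)-2-methylbutanoate | O=C1O[C@@H](C/C(C)=C/C[C@@H](O[Si](C)(C)C(C)(C)C)/C(COC(=O)[C@H](C)CC)=C/C=O)C=C1COCc1ccc(OC)cc1
F4 | step 16 | (2E)-2-{(1R,3E)-1-(tert-butyldimethylsilyloxy)-5-[(2S)-4-(hydroxymethyl)-5-oxo-2,5-dihydrofuran-2-yl]-4-methylpent-3-en-1-yl}-4-oxobut-2-en-1-yl (2R)-2-methylbutanoate | O=C1O[C@@H](C/C(C)=C/C[C@@H](O[Si](C)(C)C(C)(C)C)/C(COC(=O)[C@H](C)CC)=C/C=O)C=C1CO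
F5 | step 12 | methyl (2Z)-2-[(1R,3E,6S)-1-(tert-butyldimethylsilyloxy)-4-methyl-6-(triethylsilyloxy)octa-3,7-dien-1-yl]-4,4-diethoxybut-2-enoate | C=C[C@@H](O[Si](CC)(CC)CC)C/C(C)=C/C[C@@H](O[Si](C)(C)C(C)(C)C)/C(C(=O)OC)=C/C(OCC)OCC
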